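The numbers of this flask are those of an exercise; the rest is arithmetic.

A small charge of catalyst, 2.00 mM, is what this question turns on. Your hunch was that a slow feed protects it, but my reckoning says that depends on what you feed.

in all of them: free catalyst 10 mol%; time 4.0 h
- teal: starting material 20 mM; reagent 0.500 equiv (fed, over 1.5 h); all else is in the flask from the start; the feed brings no volume worth counting
- amber: starting material 20 mM; reagent 0.500 equiv; everything together at the start
- ochre: starting material 20 mM (fed, over 1.5 h); reagent 0.500 equiv; all else is in the flask from the start; the feed brings no volume worth counting

* the flask that comes out highest in amount of product, in percent of the starting material charged, or "all alike" when all lie within 1.5 percentage points (teal / amber / ochre / all alike)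
* product at the end, in percent of the starting material charged, teal
* product at the end, in percent of the starting material charged, amber
* product at the end, in percent of the starting material charged, ochre

    catalyst intermediate C → by-product + catalyst intermediate D (k1 = 0.023 s⁻¹)
    starting material + free catalyst → catalyst intermediate A (k2 = 1.1 M⁻¹ s⁻¹)
    reagent + catalyst intermediate B → catalyst intermediate C (k3 = 2.3 M⁻¹ s⁻¹)
    2 catalyst intermediate B → spent catalyst (k4 = 16 M⁻¹ s⁻¹)
    catalyst intermediate A → catalyst intermediate B (k5 = 0.96 s⁻¹)
    catalyst intermediate D → free catalyst + product (k6 = 0.014 s⁻¹)

- percent here means starting material units held: one spent catalyst counts as two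
- a step written with two of one species runs at k times the square of its concentration and takes two of it each time
- run time (teal): 4.0 h

Reagent is the limiting reagent: its 10.0 mM caps product at 50.0% of the starting material. Catalyst intermediate B has two exits. Capture runs at the step's constant times c(reagent), and pairing to spent catalyst runs at twice its constant times c(catalyst intermediate B). Call capture over pairing the capture ratio.

In amber, the free catalyst loads with a half-life of 31.5 s, close to the 30.1 s of capture, so catalyst intermediate B stays short of the whole charge. Two such steps in series, with pairing set aside, peak near 0.368 of the charge, and there I reckon the ratio at 0.977, with capture and pairing about level. In ochre, catalyst intermediate B can form no faster than the feed of 13.3 mM h⁻¹. Dividing that feed by the capture frequency gives c(catalyst intermediate B), and the ratio comes to 4.46, higher than amber's.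

Teal starts with no reagent in the flask. Its free catalyst loads with the same half-life of 31.5 s, and the reagent feed is 6.67 mM h⁻¹. After loading, the pairing lifetime of catalyst intermediate B roughly equals the elapsed time, while its capture lifetime shrinks as reagent accumulates. The two meet at 8.08 min, later than loading: call this the crossing time. By then c(catalyst intermediate B) is down to 0.0645 mM, or 3.23% of the catalyst charged. So I commit to the order ochre, amber, teal, with teal well behind.

The forecast says ochre, with teal 8%, amber 35% and ochre 37%, holding for ochre that “capture is efficient until catalyst runs short”. The simulation gives ochre, with teal 8.62%, amber 34.6% and ochre 39.5%, which is my order.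

Now take teal with 0.850 equiv of reagent, all else held. The feed rises to 11.3 mM h⁻¹, so the crossing time shortens to 6.19 min, earlier than teal's. That leaves 0.0841 mM of catalyst intermediate B, 1.30 times teal's figure. Multiplying by the feed ratio of 1.69 reckons the product rate at 2.21 times teal's. After 4.00 h this flask holds 15.4% product, 1.79 times teal's.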